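**Plan**
1. Retrosynthesis: the two angelates (O8, O9), then the C8/C9 diol (dihydroxylation) and a Wharton transposition lead back to a tricyclic 7,8-epoxy-1,9-dione. Its cyclobutane is cut at C10–C11 to a cis-fused cyclohexenone/cycloheptanone. That bicycle is cut at C7=C8 (metathesis), C4–C10 (ester-enolate Claisen) and C5–C11 plus C3=C4 (Michael/aldol annulation).
2. Forward: six-membered ring (organocatalytic Robinson-type annulation) → C4–C10 chain (Ireland–Claisen) → seven-membered ring (RCM) → epoxide and C1 ketone → cyclobutane and both bridged bicycles in one oxidative enolate–enolate coupling → triol → angelates.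
3. Enabling feature: C11 and C10 are the α-carbons of the C1 and C9 carbonyl groups. They lie 1,4 across the C4–C5 fusion bond of the cis-fused bicycle, with C10 axial over C11, so joining the two enolates closes the ring C4–C5–C11–C10. The 7,8-epoxide is a helper: it blocks enolisation toward C8 and carries O7.
4. Stereochemistry: C5 from the (S)-prolinol ether catalyst; C4 by suprafacial Claisen transfer from a cis C2 ester; C10 and C11 from the cis fusion in the key step; C7 by substrate-controlled enone epoxidation; C8/C9 by OsO4 anti to the O7 silyl ether; Z-alkenes from angelic acid.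

Key step: step 12

Remark: atoms are named by the longipinane numbering of the target in every intermediate: C1 ketone, C2=C3 (methyl on C3), C4 and C11 bridgeheads, C5, C6 (gem-dimethyl), C7, C8, C9 (oxygenated), C10 (quaternary, methyl).
Remark: the enol ether geometry of 9 and the configuration at C10 in 10–17 are left undefined (epimer mixture expected); C10 is planarised as an enolate in step 12.

**Step 1**
Reactants: 1 methyl 3,3-dimethylpent-4-enoate
Product: 2 3,3-dimethylpent-4-enal
Conditions: iBu2AlH (1.05 equiv), CH2Cl2, −78 °C; aq. potassium sodium tartrate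
Reagents that add atoms: none
Why: Partial reduction of the ester with iBu2AlH stops at the aldehyde because the tetrahedral aluminium hemiacetal is stable at −78 °C (standard ester-to-aldehyde reduction).

**Step 2**
Reactants: 2 3,3-dimethylpent-4-enal; 3 pent-1-en-3-one
Product: 4 (2S)-2-(2-methylbut-3-en-2-yl)-5-oxoheptanal
Conditions: (S)-2-[methoxy(diphenyl)methyl]pyrrolidine (5 mol %), ethyl 3,4-dihydroxybenzoate (20 mol %), neat, 4 °C
Reagents that add atoms: none
Why: Enamine-catalysed asymmetric Michael addition of an aldehyde to a vinyl ketone; the diphenylmethyl ether group of the (S)-catalyst shields one face of the E-enamine, which should set C5 (S in 4), the centre from which all others are relayed.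

**Step 3**
Reactants: 4 (2S)-2-(2-methylbut-3-en-2-yl)-5-oxoheptanal
Product: 5 (4R)-2-methyl-4-(2-methylbut-3-en-2-yl)cyclohex-2-en-1-one
Conditions: LiOH (0.2 equiv), iPrOH, rt
Reagents that add atoms: none
Why: Intramolecular aldol condensation (second half of a Robinson-type annulation): only the ethyl CH2 of the ketone can close a six-membered ring on the aldehyde, and C5, flanked by a quaternary carbon, should not epimerise under the mild base.

**Step 4**
Reactants: 5 (4R)-2-methyl-4-(2-methylbut-3-en-2-yl)cyclohex-2-en-1-one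
Product: 6 (1R,4R)-2-methyl-4-(2-methylbut-3-en-2-yl)cyclohex-2-en-1-ol (trans)
Conditions: NaBH4, CeCl3·7H2O, MeOH, −78 → 0 °C
Reagents that add atoms: none
Why: Luche 1,2-reduction; axial hydride delivery to C2 of the half-chair with the bulky C5 substituent equatorial should give the trans (diequatorial) allylic alcohol.

**Step 5**
Reactants: 6 (1R,4R)-2-methyl-4-(2-methylbut-3-en-2-yl)cyclohex-2-en-1-ol; 7 propanoic acid
Product: 8 (1S,4R)-2-methyl-4-(2-methylbut-3-en-2-yl)cyclohex-2-en-1-yl propanoate (cis)
Conditions: PPh3, DIAD, THF, 0 °C → rt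
Reagents that add atoms: none
Why: Mitsunobu esterification: SN2 displacement of the alkoxyphosphonium by propanoate inverts C2 and places the ester oxygen cis to the C5 substituent, as the Claisen step requires.

**Step 6**
Reactants: 8 (1S,4R)-2-methyl-4-(2-methylbut-3-en-2-yl)cyclohex-2-en-1-yl propanoate
Product: 11 2-[(1S,6R)-2-methyl-6-(2-methylbut-3-en-2-yl)cyclohex-2-en-1-yl]propanoic acid (α-epimers), via silyl ketene acetal 9 (not isolated), via trimethylsilyl ester 10 (not isolated)
Conditions: LiN(iPr)2 (1.2 equiv), THF, −78 °C; Me3SiCl/Et3N; −78 → 60 °C; then 1 M HCl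
Reagents that add atoms: none
Why: Ireland–Claisen rearrangement: the [3,3] shift is suprafacial, so the C4–C10 bond forms on the face of the breaking C2–O bond, cis to the C5 substituent (sets C4), and the alkene moves to C2=C3.

**Step 7**
Reactants: 11 2-[(1S,6R)-2-methyl-6-(2-methylbut-3-en-2-yl)cyclohex-2-en-1-yl]propanoic acid
Product: 13 N-methoxy-N-methyl-2-[(1S,6R)-2-methyl-6-(2-methylbut-3-en-2-yl)cyclohex-2-en-1-yl]propanamide, via acyl imidazolide 12 (not isolated)
Conditions: 1,1'-carbonyldiimidazole, CH2Cl2, rt; then MeNH(OMe)·HCl, rt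
Reagents that add atoms: N,O-dimethylhydroxylamine hydrochloride, CNOC.Cl
Why: Activation of the acid as the acyl imidazolide and aminolysis gives the Weinreb amide (standard amide formation).

**Step 8**
Reactants: 13 N-methoxy-N-methyl-2-[(1S,6R)-2-methyl-6-(2-methylbut-3-en-2-yl)cyclohex-2-en-1-yl]propanamide
Product: 14 4-[(1S,6R)-2-methyl-6-(2-methylbut-3-en-2-yl)cyclohex-2-en-1-yl]pent-1-en-3-one
Conditions: CH2=CHMgBr (2.5 equiv), THF, 0 °C; inverse quench into cold 1 M HCl
Reagents that add atoms: vinylmagnesium bromide, C=C[Mg]Br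
Why: Weinreb ketone synthesis: the chelated tetrahedral adduct collapses only on work-up, so no over-addition occurs, and the cold acidic inverse quench prevents conjugate addition of the released amine.

**Step 9**
Reactants: 14 4-[(1S,6R)-2-methyl-6-(2-methylbut-3-en-2-yl)cyclohex-2-en-1-yl]pent-1-en-3-one
Product: 15 (1R,7S)-2,2,6,8-tetramethylbicyclo[5.4.0]undeca-3,8-dien-5-one (cis-fused; epimers at the CHMe carbon)
Conditions: second-generation Hoveyda–Grubbs catalyst (5 mol %), toluene (2 mM), 80 °C
Reagents that add atoms: none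
Why: Ring-closing metathesis between the enone vinyl group and the neopentyl vinyl group closes the seven-membered ring at C7=C8, helped by the gem-dimethyl group and the cis disposition of the two chains; the trisubstituted ring alkene is inert.

**Step 10**
Reactants: 15 (1R,7S)-2,2,6,8-tetramethylbicyclo[5.4.0]undeca-3,8-dien-5-one
Product: 16 (1R,3S,4S,7S)-3,4-epoxy-2,2,6,8-tetramethylbicyclo[5.4.0]undec-8-en-5-one
Conditions: H2O2 (30 % aq.), NaOH, MeOH, 0 °C
Reagents that add atoms: hydrogen peroxide, OO
Why: Weitz–Scheffer nucleophilic epoxidation, chemoselective for the enone; hydroperoxide should add to C7 on the face of the ring-fusion hydrogens because the other face is blocked 1,3-diaxially by the C11 methylene, which is axial on the seven-membered ring when C6 is equatorial on the cyclohexene, and this sets C7 and C8.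

**Step 11**
Reactants: 16 (1R,3S,4S,7S)-3,4-epoxy-2,2,6,8-tetramethylbicyclo[5.4.0]undec-8-en-5-one
Product: 17 (1R,3S,4S,7S)-3,4-epoxy-2,2,6,8-tetramethylbicyclo[5.4.0]undec-8-ene-5,10-dione
Conditions: Rh2(cap)4 (cap = caprolactamate, 1 mol %), tBuOOH (5 equiv), K2CO3, CH2Cl2, rt
Reagents that add atoms: tert-butyl hydroperoxide, CC(C)(C)OO
Why: Radical allylic oxidation of the kind that converts 1-methylcyclohexenes and α-pinene-type alkenes into enones: hydrogen abstraction should occur at the unhindered secondary C1–H2 and not at the tertiary, flanked C4–H, giving the C1 ketone conjugated with C2=C3.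

**Step 12**
Reactants: 17 (1R,3S,4S,7S)-3,4-epoxy-2,2,6,8-tetramethylbicyclo[5.4.0]undec-8-ene-5,10-dione
Product: 19 (4R,5S,7S,8S,10R,11R)-7,8-epoxylongipin-2-ene-1,9-dione, via dilithium bis-enolate 18 (not isolated)
Conditions: LiN(iPr)2 (2.3 equiv), THF (5 mM), −78 °C; CuCl2 (2.5 equiv) in DMF, −78 → −20 °C
Reagents that add atoms: none
Why: Proposed new method: double kinetic deprotonation gives the C11=C1 cross-conjugated dienolate and the C9=C10 enolate (C10–H is the only enolisable position of the epoxy ketone), and one-electron oxidation of the more electron-rich, fully substituted C10 enolate by CuCl2 gives a tertiary α-keto radical that attacks C11 of the neighbouring enolate (4-exo-trig), the ketyl formed on the six-membered ring being oxidised by the second CuCl2; the closest known reaction type is the CuCl2- or Fe(acac)3-mediated oxidative coupling of ketone lithium enolates to 1,4-diketones, including intramolecular cases, which has not been shown for a cyclobutane with a quaternary carbon in a bridged skeleton. The one new bond closes the cyclobutane C4–C5–C11–C10 by a 1,4-closure across the C4–C5 fusion and thereby turns the cyclohexenone into the bicyclo[3.1.1]heptenone and the cycloheptanone into the C5/C10-bridged seven-membered ring. C10 is pseudo-axial on the six-membered ring (C6 equatorial, A(1,2) strain with the C3 methyl disfavours the other half-chair), so its π lobe lies 1,3-diaxial over that of C11. Both new stereocentres (C11 and C10) are fixed by the cis fusion at C4/C5: the tether lets each enolate bond only on the face turned to the other, and the seven-membered ring holds C9 anti and the C10 methyl syn to the enone bridge. The selectivity needed is intramolecular C–C coupling over intermolecular coupling, α-chlorination, aldol attack of C10 on C1 and opening of the epoxide; it is secured by proximity, high dilution, low temperature and complete double deprotonation (C1 masked as its enolate), and a C11 chloride, if formed, would be displaced by the C10 enolate to the same product.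

**Step 13**
Reactants: 19 (4R,5S,7S,8S,10R,11R)-7,8-epoxylongipin-2-ene-1,9-dione
Product: 21 (4R,5S,7R,10R,11R)-7-hydroxylongipina-2,8-dien-1-one, via epoxy hydrazone 20 (not isolated)
Conditions: N2H4·H2O (3 equiv), AcOH (0.5 equiv), MeOH, 0 °C → rt
Reagents that add atoms: none
Why: Wharton transposition: the more electrophilic α,β-epoxy ketone forms the hydrazone, which opens the epoxide and loses N2 to give the allylic alcohol with the C7–O configuration retained, while the β,β-disubstituted, bridgehead-flanked C1 enone should condense much more slowly.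

**Step 14**
Reactants: 21 (4R,5S,7R,10R,11R)-7-hydroxylongipina-2,8-dien-1-one
Product: 22 (4R,5S,7R,10R,11R)-7-(tert-butyldimethylsilyloxy)longipina-2,8-dien-1-one
Conditions: tBuMe2SiOTf, 2,6-lutidine, CH2Cl2, −78 → 0 °C
Reagents that add atoms: tert-butyldimethylsilyl trifluoromethanesulfonate, CC(C)(C)[Si](C)(C)OS(=O)(=O)C(F)(F)F
Why: Silylation of the hindered allylic alcohol with the silyl triflate (standard protection), needed to direct the dihydroxylation and to keep O7 free of acyl groups.

**Step 15**
Reactants: 22 (4R,5S,7R,10R,11R)-7-(tert-butyldimethylsilyloxy)longipina-2,8-dien-1-one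
Product: 23 (4R,5S,7S,8S,9S,10R,11R)-7-(tert-butyldimethylsilyloxy)-8,9-dihydroxylongipin-2-en-1-one
Conditions: OsO4 (10 mol %), N-methylmorpholine N-oxide (2 equiv), acetone–H2O, rt
Reagents that add atoms: osmium tetroxide, O=[Os](=O)(=O)=O; N-methylmorpholine N-oxide, C[N+]1([O-])CCOCC1; water, O
Why: Upjohn syn-dihydroxylation anti to the allylic silyl ether (Kishi's empirical rule) sets C8 and C9 with both hydroxyls cis to each other and trans to O7, and the conjugated trisubstituted C2=C3 alkene is much less reactive.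

**Step 16**
Reactants: 23 (4R,5S,7S,8S,9S,10R,11R)-7-(tert-butyldimethylsilyloxy)-8,9-dihydroxylongipin-2-en-1-one; 24 angelic acid ((2Z)-2-methylbut-2-enoic acid)
Product: 26 (4R,5S,7S,8S,9S,10R,11R)-7-(tert-butyldimethylsilyloxy)-1-oxolongipin-2-ene-8,9-diyl bis[(2Z)-2-methylbut-2-enoate], via mixed anhydride 25 (not isolated)
Conditions: 24 (6 equiv), 2,4,6-trichlorobenzoyl chloride (6 equiv), Et3N, toluene, rt; then 23, 80 °C
Reagents that add atoms: none
Why: Yamaguchi-type esterification through the 2,4,6-trichlorobenzoic mixed anhydride without a nucleophilic pyridine catalyst, conditions known to acylate hindered secondary alcohols without Z-to-E isomerisation of the angelate.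

**Step 17**
Reactants: 26 (4R,5S,7S,8S,9S,10R,11R)-7-(tert-butyldimethylsilyloxy)-1-oxolongipin-2-ene-8,9-diyl bis[(2Z)-2-methylbut-2-enoate]
Product: 27 (4R,5S,7S,8R,9S,10R,11R)-7-hydroxy-1-oxolongipin-2-ene-8,9-diyl bis[(2Z)-2-methylbut-2-enoate]
Conditions: HF·pyridine, pyridine–THF, 0 °C → rt
Reagents that add atoms: none
Why: Fluoride cleavage of the silyl ether under buffered, non-basic conditions should leave the angelates and the enone untouched and avoid acyl migration to O7.

**Compound list**
1 | methyl 3,3-dimethylpent-4-enoate | COC(=O)CC(C)(C)C=C | starting material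
2 | 3,3-dimethylpent-4-enal | O=CCC(C)(C)C=C | intermediate
3 | pent-1-en-3-one | C=CC(=O)CC | starting material
4 | (2S)-2-(2-methylbut-3-en-2-yl)-5-oxoheptanal | O=C[C@H](C(C)(C)C=C)CCC(=O)CC | intermediate
5 | (4R)-2-methyl-4-(2-methylbut-3-en-2-yl)cyclohex-2-en-1-one | O=C1C(C)=C[C@H](C(C)(C)C=C)CC1 | intermediate
6 | (1R,4R)-2-methyl-4-(2-methylbut-3-en-2-yl)cyclohex-2-en-1-ol (trans) | O[C@H]1C(C)=C[C@H](C(C)(C)C=C)CC1 | intermediate
7 | propanoic acid | CCC(=O)O | starting material
8 | (1S,4R)-2-methyl-4-(2-methylbut-3-en-2-yl)cyclohex-2-en-1-yl propanoate (cis) | CCC(=O)O[C@@H]1C(C)=C[C@H](C(C)(C)C=C)CC1 | intermediate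
9 | trimethylsilyl ketene acetal of 8 (enol ether geometry undefined) | CC=C(O[Si](C)(C)C)O[C@@H]1C(C)=C[C@H](C(C)(C)C=C)CC1 | intermediate
10 | trimethylsilyl 2-[(1S,6R)-2-methyl-6-(2-methylbut-3-en-2-yl)cyclohex-2-en-1-yl]propanoate (α-epimers) | C[Si](C)(C)OC(=O)C(C)[C@H]1C(C)=CCC[C@H]1C(C)(C)C=C | intermediate
11 | 2-[(1S,6R)-2-methyl-6-(2-methylbut-3-en-2-yl)cyclohex-2-en-1-yl]propanoic acid (α-epimers; ring substituents cis) | OC(=O)C(C)[C@H]1C(C)=CCC[C@H]1C(C)(C)C=C | intermediate
12 | acyl imidazolide of 11 | O=C(n1ccnc1)C(C)[C@H]1C(C)=CCC[C@H]1C(C)(C)C=C | intermediate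
13 | N-methoxy-N-methyl-2-[(1S,6R)-2-methyl-6-(2-methylbut-3-en-2-yl)cyclohex-2-en-1-yl]propanamide | CON(C)C(=O)C(C)[C@H]1C(C)=CCC[C@H]1C(C)(C)C=C | intermediate
14 | 4-[(1S,6R)-2-methyl-6-(2-methylbut-3-en-2-yl)cyclohex-2-en-1-yl]pent-1-en-3-one | C=CC(=O)C(C)[C@H]1C(C)=CCC[C@H]1C(C)(C)C=C | intermediate
15 | (1R,7S)-2,2,6,8-tetramethylbicyclo[5.4.0]undeca-3,8-dien-5-one (cis-fused; epimers at the CHMe carbon) | O=C1C=CC(C)(C)[C@@H]2CCC=C(C)[C@@H]2C1C | intermediate
16 | (1R,3S,4S,7S)-3,4-epoxy-2,2,6,8-tetramethylbicyclo[5.4.0]undec-8-en-5-one (epoxide on the face of the ring-fusion hydrogens) | O=C1[C@H]3O[C@H]3C(C)(C)[C@@H]2CCC=C(C)[C@@H]2C1C | intermediate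
17 | (1R,3S,4S,7S)-3,4-epoxy-2,2,6,8-tetramethylbicyclo[5.4.0]undec-8-ene-5,10-dione | O=C1[C@H]3O[C@H]3C(C)(C)[C@@H]2CC(=O)C=C(C)[C@@H]2C1C | intermediate
18 | dilithium bis-enolate of 17 (C11=C1–OLi and C10=C9–OLi) | [Li]OC1=C(C)[C@H]2C(C)=CC(O[Li])=C[C@H]2C(C)(C)[C@@H]3O[C@H]13 | intermediate
19 | (4R,5S,7S,8S,10R,11R)-7,8-epoxylongipin-2-ene-1,9-dione | O=C1[C@H]4O[C@H]4C(C)(C)[C@@H]2[C@H]3C(=O)C=C(C)[C@@H]2[C@@]13C | intermediate
20 | C9 hydrazone of 19 | NN=C1[C@H]4O[C@H]4C(C)(C)[C@@H]2[C@H]3C(=O)C=C(C)[C@@H]2[C@@]13C | intermediate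
21 | (4R,5S,7R,10R,11R)-7-hydroxylongipina-2,8-dien-1-one | O[C@H]1C(C)(C)[C@@H]2[C@H]3C(=O)C=C(C)[C@@H]2[C@@]3(C)C=C1 | intermediate
22 | (4R,5S,7R,10R,11R)-7-(tert-butyldimethylsilyloxy)longipina-2,8-dien-1-one | CC(C)(C)[Si](C)(C)O[C@H]1C(C)(C)[C@@H]2[C@H]3C(=O)C=C(C)[C@@H]2[C@@]3(C)C=C1 | intermediate
23 | (4R,5S,7S,8S,9S,10R,11R)-7-(tert-butyldimethylsilyloxy)-8,9-dihydroxylongipin-2-en-1-one | O[C@@H]1[C@@H](O[Si](C)(C)C(C)(C)C)C(C)(C)[C@@H]2[C@H]3C(=O)C=C(C)[C@@H]2[C@@]3(C)[C@@H]1O | intermediate
24 | angelic acid, (2Z)-2-methylbut-2-enoic acid | C/C=C(/C)C(=O)O | starting material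
25 | (2Z)-2-methylbut-2-enoic 2,4,6-trichlorobenzoic anhydride | C/C=C(/C)C(=O)OC(=O)c1c(Cl)cc(Cl)cc1Cl | intermediate
26 | (4R,5S,7S,8S,9S,10R,11R)-7-(tert-butyldimethylsilyloxy)-1-oxolongipin-2-ene-8,9-diyl bis[(2Z)-2-methylbut-2-enoate] | C/C=C(/C)C(=O)O[C@@H]1[C@@H](O[Si](C)(C)C(C)(C)C)C(C)(C)[C@@H]2[C@H]3C(=O)C=C(C)[C@@H]2[C@@]3(C)[C@@H]1OC(=O)/C(C)=C\C | intermediate
27 | (4R,5S,7S,8R,9S,10R,11R)-7-hydroxy-1-oxolongipin-2-ene-8,9-diyl bis[(2Z)-2-methylbut-2-enoate] | C/C=C(/C)C(=O)O[C@@H]1[C@@H](O)C(C)(C)[C@@H]2[C@H]3C(=O)C=C(C)[C@@H]2[C@@]3(C)[C@@H]1OC(=O)/C(C)=C\C | target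

**Total step count:** 17. **Longest linear sequence:** 17 steps (1 → 27; 3, 7 and 24 enter as single reagents).

**Steps most likely to fail**

1. Step 12 (Proposed new method). What may go wrong: closure to the strained ring may be slower than intermolecular coupling, α-chlorination without ring closure, or collapse of the C9 enolate onto the neighbouring epoxide. Fallback (from 17, back at 19), a two-electron alkylation in place of the oxidative coupling. LiN(SiMe3)2 (1.05 equiv) with Me3SiCl at −78 °C should deprotonate the less hindered C11 methylene before the tertiary C10–H and give the trimethylsilyl dienol ether of the six-membered ring F1. PhI(OH)OTs in CH2Cl2 then gives the C11 tosyloxy enone F2, the electrophile entering anti to the axial C10 substituent so that the tosylate is trans to C10. KOtBu in tBuOH–THF forms the C10 enolate, which displaces the tosylate with inversion to give 19; this is the intramolecular enolate alkylation known for closing the cyclobutane of bicyclo[3.1.1]heptanones.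

2. Step 10. What may go wrong: poor facial selectivity of hydroperoxide addition at C7 (each face of the enone carries a C6 methyl), which would carry through to the triol epimeric at C7, C8 and C9. Fallback (from 15, back at 16), reagent control in place of substrate control. Catecholborane with Me-CBS oxazaborolidine (the enantiomer giving 9S; alkenyl arm as the large group) should reduce C9 to the allylic alcohol with the hydroxyl on the face of the ring-fusion hydrogens F3. VO(acac)2/tBuOOH then delivers the epoxide syn to that hydroxyl, giving the epoxy alcohol F4. Dess–Martin periodinane restores the C9 ketone to give 16.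

3. Step 11. What may go wrong: hydrogen abstraction at the tertiary C4–H or the C3 methyl in place of C1, or over-oxidation. Fallback (from 11, back at 17), oxygen delivered through the carboxyl group in place of C–H oxidation. Iodolactonisation of 11 (iodine, NaHCO3, MeCN) closes the γ-lactone from the carboxyl oxygen to C3 with iodine anti on C2, giving the iodolactone F5. DBU (toluene, 80 °C) eliminates HI toward C1 to the unsaturated lactone F6. Me2AlN(OMe)Me (from AlMe3 and MeNH(OMe)·HCl) opens it to the hydroxy Weinreb amide F7. CH2=CHMgBr gives the hydroxy vinyl ketone F8, metathesis as in step 9 gives the bicyclic hydroxy dienone F9, and epoxidation as in step 10 gives the epoxy hydroxy enone F10. (C5H5NH)[CrO3Cl] (pyridinium chlorochromate) then effects the oxidative 1,3-transposition of the tertiary allylic alcohol to the C1 enone 17.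

**Further compounds**
F1 | step 12 | trimethylsilyl dienol ether of 17 (C11=C1–OSiMe3, C2=C3) | O=C1[C@H]3O[C@H]3C(C)(C)[C@@H]2C=C(O[Si](C)(C)C)C=C(C)[C@@H]2C1C
F2 | step 12 | C11 tosyloxy derivative of 17 (tosylate trans to C10) | O=C1[C@H]3O[C@H]3C(C)(C)[C@@H]2[C@@H](OS(=O)(=O)c4ccc(C)cc4)C(=O)C=C(C)[C@@H]2C1C
F3 | step 10 | C9 allylic alcohol from 15 (hydroxyl cis to the ring-fusion hydrogens) | O[C@H]1C=CC(C)(C)[C@@H]2CCC=C(C)[C@@H]2C1C
F4 | step 10 | 7,8-epoxy C9 alcohol (epoxide syn to the hydroxyl) | O[C@H]1[C@H]3O[C@H]3C(C)(C)[C@@H]2CCC=C(C)[C@@H]2C1C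
F5 | step 11 | iodolactone from 11 (lactone oxygen on C3, iodine on C2, anti) | O=C1O[C@@]2(C)[C@H](I)CC[C@@H](C(C)(C)C=C)[C@H]2C1C
F6 | step 11 | unsaturated lactone (C1=C2 alkene, lactone oxygen on C3) | O=C1O[C@@]2(C)C=CC[C@@H](C(C)(C)C=C)[C@H]2C1C
F7 | step 11 | hydroxy Weinreb amide (tertiary allylic alcohol at C3) | CON(C)C(=O)C(C)[C@H]1[C@@](C)(O)C=CC[C@H]1C(C)(C)C=C
F8 | step 11 | hydroxy vinyl ketone | C=CC(=O)C(C)[C@H]1[C@@](C)(O)C=CC[C@H]1C(C)(C)C=C
F9 | step 11 | bicyclic hydroxy dienone (C3 hydroxyl, C1=C2 and C7=C8 alkenes, C9 ketone) | O=C1C=CC(C)(C)[C@@H]2CC=C[C@](C)(O)[C@@H]2C1C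
F10 | step 11 | 7,8-epoxy derivative of F9 | O=C1[C@H]3O[C@H]3C(C)(C)[C@@H]2CC=C[C@](C)(O)[C@@H]2C1C
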